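## Analysis of the target

Target 15 is 2,6-dibromo-3,4-dihydroxybenzyl 2,3,6-tribromo-4,5-dihydroxybenzyl ether, in which two heavily substituted benzene rings are joined by a CH2–O–CH2 chain, with C7 on ring A and C7' on ring B. Ring A carries the chain at C1, bromine at C2 and C6, hydroxyl at C3 and C4, and its only hydrogen at C5, while ring B carries the chain at C1', bromine at C2', C5' and C6', and hydroxyl at C3' and C4'. There is no stereocenter and no ring to build besides the arenes, so the problem is purely constitutional. The two halves differ by one bromine (C5' against C5–H), so any route that brominates after the halves are joined, or that forms the ether by a reversible benzylic substitution, risks mixtures that differ by one bromine or by exchange of the halves. The sensitive groups are two catechols (oxidation to ortho-quinones), five aryl C–Br bonds (no hydrogenolysis, no palladium, no halogen–metal exchange), and a dibenzyl ether whose methylene carbons are each para to a hydroxyl (C4, C4'). A phenoxide or an acid can therefore expel the other half through a quinone methide, above all in nucleophilic solvents. The strategy rests on one feature: C1 and C1' each sit between two bromines (C2/C6 and C2'/C6'), so the corresponding C–H bonds of the bromoarenes are the most acidic ones and both rings can be attached, fully brominated, to a preformed C7–O–C7' unit by C–H metalation.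

## Retrosynthetic reasoning

**15 ⇒ 14 (four O–Si bonds).** The catechol oxygens are masked as tert-butyldimethylsilyl ethers. These can be removed by a buffered fluoride source in an aprotic solvent, which keeps every liberated phenol protonated and so avoids the quinone methide pathway. Hydrogenolysis or Lewis-acid dealkylation would attack the C–Br bonds or the benzylic ether. The silyl ethers are also bulky and poorly coordinating, which matters for the next disconnection.

**14 ⇒ 4 + 9 + 10 (C1–C7 and C1'–C7').** The two aryl–CH2 bonds are cut, not the C7–O or O–C7' bond. Forming the ether oxygen bond would require a benzylic electrophile para to oxygen on one ring, the very species that scrambles such ethers and gives symmetrical by-products. Cutting at the arene instead leaves the three-atom chain as the bifunctional electrophile 10 and makes each ring a nucleophile at the carbon between two bromines. The gain is full convergence, with all five bromines fixed before the union. The forward reaction must magnesiate 4 between its bromines to give 11, alkylate only one end of 10 to give 12, and then couple 12 with 13, the magnesium derivative of 9 at its single C–H.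

**4 ⇒ 3 ⇒ 1 (two O–Si bonds, then C–O in place of C–CHO).** After removal of the silyl groups, the 3,5-dibromo pattern of diol 3 cannot come from electrophilic bromination of an unsubstituted 1,2-dioxygenated benzene, which goes para to each oxygen. It is exactly what phenol-directed dibromination of an ortho-hydroxy aldehyde gives. A Dakin oxidation then turns the formyl carbon of the purchasable aldehyde 1 into the second oxygen.

**9 ⇒ 8 ⇒ 6 ⇒ 5 (two O–Si bonds, C–O in place of C–CHO, two C–Br bonds).** The same logic gives ring B. In aldehyde 5 the hydroxyl (ortho/para), the formyl group (meta) and the existing bromine (ortho/para) all direct to the same two carbons. Dibromination to 6 is therefore unambiguous and leaves the single hydrogen between two bromines. Dakin oxidation gives 8, and silylation gives 9.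

## Alternatives that were turned down

**Alternative 1: ring B by cycloaddition of a thiophene dioxide.** The disconnection removes C1'–C2' and C5'–C6'. In the forward direction the diene A2, which is 2,5-dibromo-3,4-bis(methoxymethoxy)thiophene 1,1-dioxide, would add thermally to the bromoalkyne A3, a ring A benzyl 3-bromopropargyl ether. Loss of the sulfone bridge as SO2 would then aromatize the adduct to the tetrakis(methoxymethyl) ether A1.
- For: every substituent of ring B is placed by construction, and the symmetric diene A2 removes any regiochemical question. On this point it is stronger than a route that relies on C–H acidity.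
- Against: A2 derives from an electron-rich 3,4-dialkoxythiophene, which is hard to oxidize to its dioxide, and such dioxides dimerize. A3 is a poor partner for A2 and would need forcing temperatures in the presence of a benzylic ether. Ring A with its C7 carbon still has to be made separately. The acetal groups of A1 come off only with acid, which is what the para-hydroxybenzyl ether tolerates least.
- Comparison: the chosen route needs far fewer steps, forms no arene ring, and ends with a fluoride deprotection. It pays for this with a metalation whose site must be controlled.

**Alternative 2: ring A from a dibromopyrone.** The disconnection removes C2–C3 and C4–C5. The 3,5-dibromo-2-pyrone A5 carries the ring B benzyloxymethyl group at its C4. It would add across its C3 and C6 to the alkyne A6, which is bis(pinacolatoboryl)acetylene, and loss of CO2 from the bridged lactone would give the diboronate A4.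
- For: the two oxygens of ring A arise from C–B bonds, and the bromines flanking C1 come from the pyrone. No acidity-governed selectivity is needed and the volatile carcinogen 10 is avoided. On these points it is as strong as or stronger than the chosen route.
- Against: A5 is a multistep target in itself. The cycloaddition of A5 with A6 needs high temperature. Turning A4 into the target needs oxidation of two C–B bonds under basic peroxide and removal of two acetates, all in the presence of free catechols and the labile ether. Ring B must still be made with its C7' carbon by other chemistry.
- Comparison: the chosen strategy uses one type of bond formation for both rings and reaches each partner in two or three steps.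

**Alternative 3: late tetrabromination directed by free phenols.** The disconnection removes the C–Br bonds at C2, C6, C2' and C6'. The bis-phenol A8 (free hydroxyl at C3 and C3', pivalate at C4 and C4', one bromine at C5') would be treated with four equivalents of an N-bromo imide to give the dipivalate A7.
- For: this is the shortest plan on paper. It needs no organometallic step and no carcinogenic linchpin, and each free hydroxyl does direct to its ortho and para carbon. On step economy it is stronger.
- Against: an acyl group on a catechol migrates easily to the neighbouring oxygen, which would redirect bromination to C5. The ortho positions C2 and C2' are flanked on both sides and will lag behind, so tri-, tetra- and pentabrominated ethers that differ by one bromine are to be expected. The brominating agent and the hydrogen bromide formed can oxidize or cleave an electron-rich dibenzyl ether. Removing the pivalates requires base, which opens the quinone methide pathway.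
- Comparison: the chosen route fixes every bromine on small, purifiable arenes before the union and never exposes the ether to electrophilic halogen.

Key step: step 6

Remark on the chemistry: 10 is a volatile carcinogen and is assumed to be handled, stripped and quenched (aqueous ammonia trap) in closed apparatus. TMPMgCl·LiCl is used as its THF solution.

## Route

Step 1
Reactants: 1 3,5-dibromo-2-hydroxybenzaldehyde
Product: 3 3,5-dibromobenzene-1,2-diol, via 3,5-dibromo-2-hydroxyphenyl formate 2 (not isolated)
Conditions: H2O2 (30% aq, 1.2 equiv), NaOH (2.2 equiv), H2O/THF, 0 °C → rt, argon; then HCl (aq)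
Reagents that add atoms: hydrogen peroxide, OO
Why: Dakin oxidation; hydroperoxide adds to the aldehyde, the phenoxide-bearing aryl group migrates to oxygen to give formate 2, and the alkaline medium saponifies it, a standard conversion for 3,5-dihalosalicylaldehydes.

Step 2
Reactants: 3 3,5-dibromobenzene-1,2-diol
Product: 4 3,5-dibromo-1,2-bis(tert-butyldimethylsilyloxy)benzene
Conditions: TBSCl (2.5 equiv), imidazole (5 equiv), DMF, rt
Reagents that add atoms: tert-butyldimethylsilyl chloride, CC(C)(C)[Si](C)(C)Cl
Why: Imidazole-promoted silylation of phenols; both hydroxyls are acidic and only one is flanked by bromine, so the bis-silyl ether should form cleanly.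

Step 3
Reactants: 5 2-bromo-6-hydroxybenzaldehyde
Product: 6 2,3,5-tribromo-6-hydroxybenzaldehyde
Conditions: Br2 (2.1 equiv), AcOH, rt
Reagents that add atoms: bromine, BrBr
Why: Electrophilic aromatic bromination; the hydroxyl (ortho/para), the formyl group (meta) and the bromine already present (ortho/para) all direct to the same two carbons, so the one remaining hydrogen ends up between two bromines.

Step 4
Reactants: 6 2,3,5-tribromo-6-hydroxybenzaldehyde
Product: 8 3,4,6-tribromobenzene-1,2-diol, via 2,3,5-tribromo-6-hydroxyphenyl formate 7 (not isolated)
Conditions: H2O2 (30% aq, 1.3 equiv), NaOH (2.2 equiv), H2O/THF, 0 °C → rt, argon; then HCl (aq)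
Reagents that add atoms: hydrogen peroxide, OO
Why: Dakin oxidation as in step 1; the ortho phenoxide makes aryl migration win over hydride migration despite the three bromines, and formate 7 is hydrolysed in the same pot.

Step 5
Reactants: 8 3,4,6-tribromobenzene-1,2-diol
Product: 9 3,4,6-tribromo-1,2-bis(tert-butyldimethylsilyloxy)benzene
Conditions: TBSCl (3 equiv), imidazole (6 equiv), DMAP (cat.), DMF, rt → 40 °C
Reagents that add atoms: tert-butyldimethylsilyl chloride, CC(C)(C)[Si](C)(C)Cl
Why: Silylation of phenols as in step 2; both hydroxyls are flanked by bromine but are strongly acidic, so excess reagent and gentle warming should carry the reaction to the bis-silyl ether.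

Step 6
Reactants: 4 3,5-dibromo-1,2-bis(tert-butyldimethylsilyloxy)benzene; 9 3,4,6-tribromo-1,2-bis(tert-butyldimethylsilyloxy)benzene; 10 bis(chloromethyl) ether
Product: 14 2,6-dibromo-3,4-bis(tert-butyldimethylsilyloxy)benzyl 2,3,6-tribromo-4,5-bis(tert-butyldimethylsilyloxy)benzyl ether, via 2,6-dibromo-3,4-bis(tert-butyldimethylsilyloxy)phenylmagnesium chloride 11 (not isolated), via 1,3-dibromo-2-[(chloromethoxy)methyl]-4,5-bis(tert-butyldimethylsilyloxy)benzene 12 (not isolated), via 2,3,6-tribromo-4,5-bis(tert-butyldimethylsilyloxy)phenylmagnesium chloride 13 (not isolated)
Conditions: (a) 4, TMPMgCl·LiCl (1.05 equiv), THF, 0 °C; (b) cannulate into 10 (8 equiv), THF, −40 °C; (c) strip volatiles under vacuum, toluene chase; (d) THF, add 13 [separate flask: 9 (1.6 equiv), TMPMgCl·LiCl (1.5 equiv), THF, −20 °C], −40 → 0 °C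
Reagents that add atoms: none
Why: Proposed new method: the hindered magnesium amide removes the proton flanked by two C–Br bonds (C4–H of 4, the single C–H of 9) without touching a C–Br bond, and each arylmagnesium then displaces chloride from an α-chloro ether whose ionisation is assisted by the ether oxygen and by magnesium, first on 10 to give 12 (again an α-chloro ether) and then on 12, so that C1–C7 and C1'–C7' form and the C7–O–C7' unit is transferred intact. The closest known reaction types are the alkylation of aryl Grignard reagents by chloromethyl ethers and the TMPMgCl·LiCl magnesiation of polyhaloarenes between two halogens; the new element is the sequential use of both chlorides of 10 by two different arylmagnesium reagents. No ring is closed and no stereocenter is created. Three selectivities are needed. In 4 the site C4 should win over C6 because it has two acidifying ortho bromines against one, and because the bulky, poorly coordinating silyl ether beside C6 keeps the base away. Mono-alkylation of 10 is enforced by adding 11 inversely to a large excess of 10 at low temperature and removing the excess before 13 is introduced. In the second stage 9 is kept in slight excess over the base so that no magnesium amide remains to attack 12, 13 is used in excess over 12 to cover quenching by ammonium salts, and both arylmagnesium reagents are held at or below 0 °C so that ortho-bromo elimination to an aryne does not start.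

Step 7
Reactants: 14 2,6-dibromo-3,4-bis(tert-butyldimethylsilyloxy)benzyl 2,3,6-tribromo-4,5-bis(tert-butyldimethylsilyloxy)benzyl ether
Product: 15 2,6-dibromo-3,4-dihydroxybenzyl 2,3,6-tribromo-4,5-dihydroxybenzyl ether (target)
Conditions: Bu4NF (4.4 equiv), AcOH (6 equiv), THF, 0 °C, argon; pH 4 buffer work-up, no alcohol solvents
Reagents that add atoms: none
Why: Fluoride-mediated cleavage of aryl silyl ethers, driven by the Si–F bond and by the good brominated phenoxide leaving groups; acetic acid protonates each phenoxide as it forms, which should suppress quinone methide formation at C7 and C7' and oxidation of the catechols.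

## Compound list

1 | 3,5-dibromo-2-hydroxybenzaldehyde | O=Cc1cc(Br)cc(Br)c1O | starting material
2 | 3,5-dibromo-2-hydroxyphenyl formate | O=COc1cc(Br)cc(Br)c1O | intermediate
3 | 3,5-dibromobenzene-1,2-diol | Oc1cc(Br)cc(Br)c1O | intermediate
4 | 3,5-dibromo-1,2-bis(tert-butyldimethylsilyloxy)benzene | CC(C)(C)[Si](C)(C)Oc1cc(Br)cc(Br)c1O[Si](C)(C)C(C)(C)C | intermediate
5 | 2-bromo-6-hydroxybenzaldehyde | O=Cc1c(O)cccc1Br | starting material
6 | 2,3,5-tribromo-6-hydroxybenzaldehyde | O=Cc1c(O)c(Br)cc(Br)c1Br | intermediate
7 | 2,3,5-tribromo-6-hydroxyphenyl formate | O=COc1c(O)c(Br)cc(Br)c1Br | intermediate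
8 | 3,4,6-tribromobenzene-1,2-diol | Oc1c(O)c(Br)cc(Br)c1Br | intermediate
9 | 3,4,6-tribromo-1,2-bis(tert-butyldimethylsilyloxy)benzene | CC(C)(C)[Si](C)(C)Oc1c(Br)cc(Br)c(Br)c1O[Si](C)(C)C(C)(C)C | intermediate
10 | bis(chloromethyl) ether | ClCOCCl | starting material
11 | [2,6-dibromo-3,4-bis(tert-butyldimethylsilyloxy)phenyl]magnesium chloride (LiCl complex in THF) | CC(C)(C)[Si](C)(C)Oc1cc(Br)c([Mg]Cl)c(Br)c1O[Si](C)(C)C(C)(C)C | intermediate
12 | 1,3-dibromo-2-[(chloromethoxy)methyl]-4,5-bis(tert-butyldimethylsilyloxy)benzene | CC(C)(C)[Si](C)(C)Oc1cc(Br)c(COCCl)c(Br)c1O[Si](C)(C)C(C)(C)C | intermediate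
13 | [2,3,6-tribromo-4,5-bis(tert-butyldimethylsilyloxy)phenyl]magnesium chloride (LiCl complex in THF) | CC(C)(C)[Si](C)(C)Oc1c(Br)c([Mg]Cl)c(Br)c(Br)c1O[Si](C)(C)C(C)(C)C | intermediate
14 | 2,6-dibromo-3,4-bis(tert-butyldimethylsilyloxy)benzyl 2,3,6-tribromo-4,5-bis(tert-butyldimethylsilyloxy)benzyl ether | CC(C)(C)[Si](C)(C)Oc1cc(Br)c(COCc2c(Br)c(O[Si](C)(C)C(C)(C)C)c(O[Si](C)(C)C(C)(C)C)c(Br)c2Br)c(Br)c1O[Si](C)(C)C(C)(C)C | intermediate
15 | 2,6-dibromo-3,4-dihydroxybenzyl 2,3,6-tribromo-4,5-dihydroxybenzyl ether | Oc1cc(Br)c(COCc2c(Br)c(O)c(O)c(Br)c2Br)c(Br)c1O | target

## Step count and risks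

Total step count: 7. Longest linear sequence: 5 steps (steps 3, 4, 5, 6 and 7, from 5 to 15).

**Step 6 (key step, carries the new method).** Three things are most likely to go wrong:
- slow or misdirected magnesiation of 4 (attack at C6, followed by silyl migration from oxygen to carbon);
- double arylation of 10 by 11 despite inverse addition;
- loss of 12 during evaporation through reaction with the liberated amine.

The fallback sets out from 4 and returns to the route at 12, and uses only known reaction types. LiN(iPr)2 (LDA) in THF at −78 °C, the established deprotonation of 1,3-dibromoarenes between the halogens, would give [2,6-dibromo-3,4-bis(tert-butyldimethylsilyloxy)phenyl]lithium F1. Quenching with DMF, followed by aqueous NH4Cl work-up, would give 2,6-dibromo-3,4-bis(tert-butyldimethylsilyloxy)benzaldehyde F2. Reduction with iBu2AlH in CH2Cl2 at −78 °C avoids alkoxide, which would endanger the silyl ether para to the carbonyl, and would give [2,6-dibromo-3,4-bis(tert-butyldimethylsilyloxy)phenyl]methanol F3. Paraformaldehyde and TMSCl in CH2Cl2 at 0 °C, the usual preparation of chloromethyl ethers from alcohols, would convert F3 into 12. Here 12 is an isolated, amine-free, monofunctional electrophile. Addition of 13, made from 9 as in step 6, to 12 in THF at −40 → 0 °C then gives 14 by the known alkylation of an aryl Grignard reagent with a chloromethyl ether.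

**Step 7.** The danger is heterolysis of the C7–O or C7'–O bond through a para-quinone methide if phenoxide builds up, together with air oxidation of the catecholates. The fallback sets out from 14 and returns at 15, and changes the bond cleaved in the last operation. Bu4NF in THF with excess acetic anhydride at 0 °C would trap each phenoxide as it is released and give 2,6-dibromo-3,4-diacetoxybenzyl 2,3,6-tribromo-4,5-diacetoxybenzyl ether F4, which is stable and can be purified. Hydrazinium acetate in DMF at rt, a buffered hydrazinolysis of aryl acetates in an aprotic medium, would then give 15.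

**Step 4.** The aldehyde of 6 is flanked on both sides and the ring is electron-poor. The peroxide adduct may therefore collapse by hydride migration to the carboxylic acid, or the product may be over-oxidised in alkaline peroxide. The fallback sets out from 3 and returns at 8; it makes no new compound, hence the entry F0. It replaces the oxidation with an amine-directed ortho-bromination of a phenol: NBS (1.0 equiv) with catalytic diisopropylamine in CH2Cl2 at 0 °C. In 3 only one hydroxyl has free ortho and para positions, and the para carbon lies between two bromines, so bromine should enter ortho and give 8 directly. The price is possible over-bromination, which is why this is not the main route.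

## Further compounds

F1 | step 6 | [2,6-dibromo-3,4-bis(tert-butyldimethylsilyloxy)phenyl]lithium | [Li]c1c(Br)cc(O[Si](C)(C)C(C)(C)C)c(O[Si](C)(C)C(C)(C)C)c1Br
F2 | step 6 | 2,6-dibromo-3,4-bis(tert-butyldimethylsilyloxy)benzaldehyde | CC(C)(C)[Si](C)(C)Oc1cc(Br)c(C=O)c(Br)c1O[Si](C)(C)C(C)(C)C
F3 | step 6 | [2,6-dibromo-3,4-bis(tert-butyldimethylsilyloxy)phenyl]methanol | CC(C)(C)[Si](C)(C)Oc1cc(Br)c(CO)c(Br)c1O[Si](C)(C)C(C)(C)C
F4 | step 7 | 2,6-dibromo-3,4-diacetoxybenzyl 2,3,6-tribromo-4,5-diacetoxybenzyl ether | CC(=O)Oc1cc(Br)c(COCc2c(Br)c(OC(C)=O)c(OC(C)=O)c(Br)c2Br)c(Br)c1OC(C)=O
F0 | step 4 | none | none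
A1 | alternative 1 | tetrakis(methoxymethyl) ether of the target | COCOc1c(OCOC)c(Br)c(COCc2c(Br)c(OCOC)c(OCOC)cc2Br)c(Br)c1Br
A2 | alternative 1 | 2,5-dibromo-3,4-bis(methoxymethoxy)thiophene 1,1-dioxide | COCOC1=C(Br)S(=O)(=O)C(Br)=C1OCOC
A3 | alternative 1 | 1,3-dibromo-2-{[(3-bromoprop-2-yn-1-yl)oxy]methyl}-4,5-bis(methoxymethoxy)benzene | COCOc1cc(Br)c(COCC#CBr)c(Br)c1OCOC
A4 | alternative 2 | 2,3,6-tribromo-4,5-diacetoxybenzyl 2,6-dibromo-3,4-bis(pinacolatoboryl)benzyl ether | CC(=O)Oc1c(OC(C)=O)c(Br)c(COCc2c(Br)c(B3OC(C)(C)C(C)(C)O3)c(B3OC(C)(C)C(C)(C)O3)cc2Br)c(Br)c1Br
A5 | alternative 2 | 3,5-dibromo-4-{[(2,3,6-tribromo-4,5-diacetoxyphenyl)methoxy]methyl}-2H-pyran-2-one | O=C1OC=C(Br)C(COCc2c(Br)c(OC(C)=O)c(OC(C)=O)c(Br)c2Br)=C1Br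
A6 | alternative 2 | bis(pinacolatoboryl)acetylene | CC1(C)OB(C#CB2OC(C)(C)C(C)(C)O2)OC1(C)C
A7 | alternative 3 | 4,4'-di-O-pivaloyl derivative of the target | CC(C)(C)C(=O)Oc1cc(Br)c(COCc2c(Br)c(O)c(OC(=O)C(C)(C)C)c(Br)c2Br)c(Br)c1O
A8 | alternative 3 | 3-hydroxy-4-pivaloyloxybenzyl 3-bromo-5-hydroxy-4-pivaloyloxybenzyl ether | CC(C)(C)C(=O)Oc1ccc(COCc2cc(Br)c(OC(=O)C(C)(C)C)c(O)c2)cc1O
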